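The ten-membered carbocycle is cut twice, at C6–C7 and C8–C9 (germacrane numbering: C1–O–C5 ether bridge, C6 lactone carbinol, C8 ester carbinol, C9=C10), which excises C7–C8 together with the acrylate carbons C11–C13. The key step exploits that C6 and C8 are both carbinol carbons flanking C7, the γ-carbon of the α-methylene lactone ring: this triad maps onto a 3-(bromomethyl)-5-menthyloxybutenolide. In one pot, CrCl2 allylates the C6 aldehyde of a cis-2,6-disubstituted tetrahydropyran with this linchpin, the alkoxide translactonises and thereby releases the C8 aldehyde, and NiCl2 then closes the carbocycle through the C9 alkenyl iodide; lactone, ring and C6, C7, C8 arise together.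

Key step: step 16

Remark on numbering: C1–C10 are the ring carbons (C1 and C5 the ether carbons, C4 the spiro-epoxide carbon, C15 its CH2), C11–C13 the lactone acrylate carbons (C12 carbonyl, C13 methylene), C14 the formyl carbon; the target is (1R,4R,5R,6S,7R,8R).

Remark on assumptions: 1, 4 and 16 are taken as commercial; 21 is drawn as the free alcohol although it forms as its chromium alkoxide.

**Alkenyl iodide**

Step 1
Reactants: 1 tert-butyl(diphenyl)(prop-2-yn-1-yloxy)silane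
Product: 2 tert-butyl{[(2Z)-2-(tributylstannyl)-3-(trimethylsilyl)prop-2-en-1-yl]oxy}diphenylsilane
Conditions: Me3SiSnBu3, Pd(PPh3)4 (cat.), THF, 65 °C
Reagents that add atoms: trimethyl(tributylstannyl)silane, C[Si](C)(C)[Sn](CCCC)(CCCC)CCCC
Why: Palladium-catalysed cis-silylstannylation of a terminal alkyne is regio- and stereospecific, tin ending on the internal and silicon on the terminal carbon on the same side, which fixes the later cis relationship of C8 and C1 across C9=C10.

Step 2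
Reactants: 2 tert-butyl{[(2Z)-2-(tributylstannyl)-3-(trimethylsilyl)prop-2-en-1-yl]oxy}diphenylsilane
Product: 3 tert-butyl{[(2Z)-2-iodo-3-(trimethylsilyl)prop-2-en-1-yl]oxy}diphenylsilane
Conditions: I2, CH2Cl2, 0 °C
Reagents that add atoms: iodine, II
Why: Iododestannylation proceeds with retention at the far more reactive C–Sn bond and keeps the C–Si bond as the masked C9 nucleophile.

**Tetrahydropyran aldehyde**

Step 3
Reactants: 4 D-glucal
Product: 5 (1R)-1-(furan-2-yl)ethane-1,2-diol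
Conditions: InCl3·3H2O (cat.), MeCN, rt
Reagents that add atoms: none
Why: Lewis-acid-catalysed hydration of the glycal, ring opening and cyclodehydration onto the C4 hydroxyl give the furan, while the C5 carbinol of the sugar is untouched and becomes the (R)-configured carbinol that ends as C5 of the target.

Step 4
Reactants: 5 (1R)-1-(furan-2-yl)ethane-1,2-diol
Product: 6 (1R)-2-{[tert-butyl(dimethyl)silyl]oxy}-1-(furan-2-yl)ethan-1-ol
Conditions: TBSCl, imidazole, CH2Cl2, 0 °C
Reagents that add atoms: tert-butyl(chloro)dimethylsilane, CC(C)(C)[Si](C)(C)Cl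
Why: Silylation is selective for the less hindered primary hydroxyl and leaves the furyl carbinol free for the ring expansion.

Step 5
Reactants: 6 (1R)-2-{[tert-butyl(dimethyl)silyl]oxy}-1-(furan-2-yl)ethan-1-ol; 3 tert-butyl{[(2Z)-2-iodo-3-(trimethylsilyl)prop-2-en-1-yl]oxy}diphenylsilane
Product: 8 (1R)-2-{[tert-butyl(dimethyl)silyl]oxy}-1-{5-[(1Z)-3-{[tert-butyl(diphenyl)silyl]oxy}-1-(trimethylsilyl)prop-1-en-2-yl]furan-2-yl}ethan-1-ol, via furyl boronate 7 (not isolated)
Conditions: [Ir(OMe)(cod)]2 (cat.), 4,4'-di-tert-butyl-2,2'-bipyridine, B2pin2, THF, 50 °C; then 3, Pd(dppf)Cl2 (cat.), aq. K3PO4, 50 °C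
Reagents that add atoms: none
Why: Iridium-catalysed C–H borylation of a 2-substituted furan goes to the free α-position for steric reasons, and the boronate is used at once in a Suzuki–Miyaura coupling that retains the geometry of 3.

Step 6
Reactants: 8 (1R)-2-{[tert-butyl(dimethyl)silyl]oxy}-1-{5-[(1Z)-3-{[tert-butyl(diphenyl)silyl]oxy}-1-(trimethylsilyl)prop-1-en-2-yl]furan-2-yl}ethan-1-ol
Product: 9 (2R)-2-({[tert-butyl(dimethyl)silyl]oxy}methyl)-6-[(1Z)-3-{[tert-butyl(diphenyl)silyl]oxy}-1-(trimethylsilyl)prop-1-en-2-yl]-6-hydroxy-2H-pyran-3(6H)-one (both C6 epimers)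
Conditions: VO(acac)2 (cat.), t-BuOOH, CH2Cl2, 0 °C to rt
Reagents that add atoms: tert-butyl hydroperoxide, CC(C)(C)OO
Why: Achmatowicz rearrangement: hydroxyl-directed oxidation of the furan gives the ene-dione, which closes to the six-membered hemiketal with the C4 ketone in place, and the carbinol centre is not touched.

Step 7
Reactants: 9 (2R)-2-({[tert-butyl(dimethyl)silyl]oxy}methyl)-6-[(1Z)-3-{[tert-butyl(diphenyl)silyl]oxy}-1-(trimethylsilyl)prop-1-en-2-yl]-6-hydroxy-2H-pyran-3(6H)-one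
Product: 10 (2R,6R)-2-({[tert-butyl(dimethyl)silyl]oxy}methyl)-6-[(1Z)-3-{[tert-butyl(diphenyl)silyl]oxy}-1-(trimethylsilyl)prop-1-en-2-yl]-2H-pyran-3(6H)-one
Conditions: Et3SiH, CF3CO2H, CH2Cl2, −40 °C
Reagents that add atoms: none
Why: Kishi-type ionic reduction: the oxocarbenium ion from the hemiketal takes hydride axially, anti to the C5 side chain, which sets C1 and gives the 2,6-cis ring.

Step 8
Reactants: 10 (2R,6R)-2-({[tert-butyl(dimethyl)silyl]oxy}methyl)-6-[(1Z)-3-{[tert-butyl(diphenyl)silyl]oxy}-1-(trimethylsilyl)prop-1-en-2-yl]-2H-pyran-3(6H)-one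
Product: 11 (2R,6R)-2-({[tert-butyl(dimethyl)silyl]oxy}methyl)-6-[(1Z)-3-{[tert-butyl(diphenyl)silyl]oxy}-1-(trimethylsilyl)prop-1-en-2-yl]oxan-3-one
Conditions: H2 (1 atm), RhCl(PPh3)3 (cat.), benzene, rt
Reagents that add atoms: none
Why: Homogeneous hydrogenation reduces the unhindered cis-disubstituted enone alkene but not the hindered trisubstituted vinylsilane, and causes no allylic C–O hydrogenolysis.

Step 9
Reactants: 11 (2R,6R)-2-({[tert-butyl(dimethyl)silyl]oxy}methyl)-6-[(1Z)-3-{[tert-butyl(diphenyl)silyl]oxy}-1-(trimethylsilyl)prop-1-en-2-yl]oxan-3-one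
Product: 12 (3R,4R,6R)-4-({[tert-butyl(dimethyl)silyl]oxy}methyl)-6-[(1Z)-3-{[tert-butyl(diphenyl)silyl]oxy}-1-(trimethylsilyl)prop-1-en-2-yl]-1,5-dioxaspiro[2.5]octane
Conditions: Me3S+ I−, KN(SiMe3)2, THF, −10 to 0 °C
Reagents that add atoms: trimethylsulfonium iodide, C[S+](C)C.[I-]
Why: Corey–Chaykovsky epoxidation: the small sulfonium ylide should add irreversibly along the axial trajectory of the diequatorial chair, as small carbon nucleophiles do with tetrahydropyran-3-ones, so that C15 becomes axial and cis to the C5 side chain and the epoxide oxygen equatorial, which is the C4 configuration of the target.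

Step 10
Reactants: 12 (3R,4R,6R)-4-({[tert-butyl(dimethyl)silyl]oxy}methyl)-6-[(1Z)-3-{[tert-butyl(diphenyl)silyl]oxy}-1-(trimethylsilyl)prop-1-en-2-yl]-1,5-dioxaspiro[2.5]octane
Product: 13 (3R,4R,6R)-4-({[tert-butyl(dimethyl)silyl]oxy}methyl)-6-[(1Z)-3-{[tert-butyl(diphenyl)silyl]oxy}-1-iodoprop-1-en-2-yl]-1,5-dioxaspiro[2.5]octane
Conditions: NIS, MeCN/ClCH2CN, 0 °C to rt, dark
Reagents that add atoms: N-iodosuccinimide, O=C1CCC(=O)N1I
Why: Electrophilic ipso-iododesilylation of the vinylsilane proceeds with retention of geometry through the β-silyl cation under neutral conditions that spare the epoxide.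

Step 11
Reactants: 13 (3R,4R,6R)-4-({[tert-butyl(dimethyl)silyl]oxy}methyl)-6-[(1Z)-3-{[tert-butyl(diphenyl)silyl]oxy}-1-iodoprop-1-en-2-yl]-1,5-dioxaspiro[2.5]octane
Product: 14 [(3R,4R,6R)-6-[(1Z)-3-{[tert-butyl(diphenyl)silyl]oxy}-1-iodoprop-1-en-2-yl]-1,5-dioxaspiro[2.5]octan-4-yl]methanol
Conditions: HF·pyridine, pyridine, THF, 0 °C
Reagents that add atoms: none
Why: Buffered HF·pyridine cleaves the primary alkyl TBS ether much faster than the bulkier TBDPS ether and is tolerated by the epoxide.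

Step 12
Reactants: 14 [(3R,4R,6R)-6-[(1Z)-3-{[tert-butyl(diphenyl)silyl]oxy}-1-iodoprop-1-en-2-yl]-1,5-dioxaspiro[2.5]octan-4-yl]methanol
Product: 15 (3R,4S,6R)-6-[(1Z)-3-{[tert-butyl(diphenyl)silyl]oxy}-1-iodoprop-1-en-2-yl]-1,5-dioxaspiro[2.5]octane-4-carbaldehyde
Conditions: Dess–Martin periodinane, NaHCO3, CH2Cl2, 0 °C to rt
Reagents that add atoms: none
Why: Dess–Martin oxidation under buffered conditions gives the α-alkoxy aldehyde without epimerisation at C5 (the descriptor changes only because the formyl group now outranks C4), and the aldehyde is used crude.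

**Linchpin**

Step 13
Reactants: 16 (5R)-5-{[(1R,2S,5R)-5-methyl-2-(propan-2-yl)cyclohexyl]oxy}furan-2(5H)-one
Product: 18 (5R)-3-bromo-5-{[(1R,2S,5R)-5-methyl-2-(propan-2-yl)cyclohexyl]oxy}furan-2(5H)-one, via dibromide 17 (not isolated)
Conditions: Br2, CH2Cl2, 0 °C; then Et3N, 0 °C
Reagents that add atoms: bromine, BrBr
Why: Bromine addition to the enoate followed by E1cB loss of HBr (acidic α-hydrogen, β-bromide) gives the α-bromobutenolide, and the acetal centre is not involved.

Step 14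
Reactants: 18 (5R)-3-bromo-5-{[(1R,2S,5R)-5-methyl-2-(propan-2-yl)cyclohexyl]oxy}furan-2(5H)-one
Product: 19 (5R)-3-(hydroxymethyl)-5-{[(1R,2S,5R)-5-methyl-2-(propan-2-yl)cyclohexyl]oxy}furan-2(5H)-one
Conditions: Bu3SnCH2OH, Pd(PPh3)4 (cat.), 1,4-dioxane, 90 °C
Reagents that add atoms: (tributylstannyl)methanol, CCCC[Sn](CO)(CCCC)CCCC
Why: Stille coupling transfers the hydroxymethyl group to the α-bromo enoate under neutral conditions that do not epimerise the acetal.

Step 15
Reactants: 19 (5R)-3-(hydroxymethyl)-5-{[(1R,2S,5R)-5-methyl-2-(propan-2-yl)cyclohexyl]oxy}furan-2(5H)-one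
Product: 20 (5R)-3-(bromomethyl)-5-{[(1R,2S,5R)-5-methyl-2-(propan-2-yl)cyclohexyl]oxy}furan-2(5H)-one
Conditions: CBr4, PPh3, CH2Cl2, 0 °C
Reagents that add atoms: carbon tetrabromide, BrC(Br)(Br)Br
Why: The Appel reaction converts the primary allylic alcohol into the bromide under neutral conditions.

**Union and endgame**

Step 16
Reactants: 15 (3R,4S,6R)-6-[(1Z)-3-{[tert-butyl(diphenyl)silyl]oxy}-1-iodoprop-1-en-2-yl]-1,5-dioxaspiro[2.5]octane-4-carbaldehyde; 20 (5R)-3-(bromomethyl)-5-{[(1R,2S,5R)-5-methyl-2-(propan-2-yl)cyclohexyl]oxy}furan-2(5H)-one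
Product: 23 (1R,4R,5R,6S,7R,8R,9Z)-14-{[tert-butyl(diphenyl)silyl]oxy}-8-hydroxy-1,5:4,15-diepoxygermacra-9,11(13)-dien-6,12-olide, via allylation adduct 21 (not isolated), via lactone aldehyde 22 (not isolated)
Conditions: CrCl2 (8 equiv), THF, 0 °C to rt, 20 added slowly; then DMF (to 2 mM), NiCl2 (cat.), rt
Reagents that add atoms: none
Why: Proposed new method: CrCl2 reduces the allylic bromide of 20 (alkenyl iodides are inert to CrCl2 without nickel) to an allylchromium that adds through its γ-carbon C7 to the C6 aldehyde in a Zimmerman–Traxler chair, the trivalent-chromium alkoxide then attacks the activated pseudo-ester carbonyl, which forms the C6–O–C12 lactone and releases the C8 aldehyde with loss of mentholate, and added NiCl2 turns the C9 iodide into an alkenylchromium that adds to C8. The closest known reaction types are the chromium-mediated 2-(alkoxycarbonyl)allylation of aldehydes with 3-(bromomethyl)butenolides and the Nozaki–Hiyama–Kishi closure of ether-bridged medium rings; the in-situ unmasking of the second electrophile by translactonisation of a 5-alkoxybutenolide is the new element. Ring closures: the γ-lactone by 5-exo-trig acyl substitution, and the ten-membered carbocycle (an eight-membered oxocene counted through the ether oxygen) by exo-trig 1,2-addition, helped by the cis-2,6-substituted tetrahydropyran that holds C9 near C8. Stereocontrol: C7 is set by attack anti to the menthyloxy group on C8 (auxiliary control), C6 by the chair with the ring-locked E-type allyl unit (anti adduct, hence the trans-lactone; this reagent control is asked to override the Felkin–Anh preference of the α-alkoxy aldehyde), and C8 by substrate control in the ring closure, the chromium-bound carbonyl oxygen being expected outside the forming ring and anti to C6. The step needs cross-coupling over self-coupling and allyl-before-alkenyl activation: the linchpin carries no free aldehyde until it is attached, and nickel is withheld until the allylation is over.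

Step 17
Reactants: 23 (1R,4R,5R,6S,7R,8R,9Z)-14-{[tert-butyl(diphenyl)silyl]oxy}-8-hydroxy-1,5:4,15-diepoxygermacra-9,11(13)-dien-6,12-olide
Product: 24 (1R,4R,5R,6S,7R,8R,9Z)-14-{[tert-butyl(diphenyl)silyl]oxy}-8-(methacryloyloxy)-1,5:4,15-diepoxygermacra-9,11(13)-dien-6,12-olide
Conditions: methacrylic anhydride, Et3N, DMAP (cat.), CH2Cl2, 0 °C to rt
Reagents that add atoms: methacrylic anhydride, C=C(C)C(=O)OC(=O)C(C)=C
Why: DMAP-catalysed acylation of the secondary allylic alcohol proceeds with retention at C8.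

Step 18
Reactants: 24 (1R,4R,5R,6S,7R,8R,9Z)-14-{[tert-butyl(diphenyl)silyl]oxy}-8-(methacryloyloxy)-1,5:4,15-diepoxygermacra-9,11(13)-dien-6,12-olide
Product: 25 (1R,4R,5R,6S,7R,8R,9Z)-14-hydroxy-8-(methacryloyloxy)-1,5:4,15-diepoxygermacra-9,11(13)-dien-6,12-olide
Conditions: HF·pyridine, pyridine, THF, 0 °C to rt
Reagents that add atoms: none
Why: Buffered fluoride cleaves the Si–O bond selectively, and the conjugate acceptors and the epoxide tolerate HF·pyridine in pyridine; acyl migration from O8 is excluded because C8 and C14 are trans on the alkene.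

Step 19
Reactants: 25 (1R,4R,5R,6S,7R,8R,9Z)-14-hydroxy-8-(methacryloyloxy)-1,5:4,15-diepoxygermacra-9,11(13)-dien-6,12-olide
Product: 26 (1R,4R,5R,6S,7R,8R,9E)-8-(methacryloyloxy)-14-oxo-1,5:4,15-diepoxygermacra-9,11(13)-dien-6,12-olide
Conditions: MnO2, CH2Cl2, rt
Reagents that add atoms: none
Why: MnO2 oxidises the primary allylic alcohol selectively to the enal and leaves the other functional groups alone (the descriptor becomes 9E only because the formyl group outranks C1).

**Compound list**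

1 | tert-butyl(diphenyl)(prop-2-yn-1-yloxy)silane | C#CCO[Si](c1ccccc1)(c1ccccc1)C(C)(C)C | starting material
2 | tert-butyl{[(2Z)-2-(tributylstannyl)-3-(trimethylsilyl)prop-2-en-1-yl]oxy}diphenylsilane | C[Si](C)(C)/C=C(\[Sn](CCCC)(CCCC)CCCC)CO[Si](c1ccccc1)(c1ccccc1)C(C)(C)C | intermediate
3 | tert-butyl{[(2Z)-2-iodo-3-(trimethylsilyl)prop-2-en-1-yl]oxy}diphenylsilane | C[Si](C)(C)/C=C(\I)CO[Si](c1ccccc1)(c1ccccc1)C(C)(C)C | intermediate
4 | D-glucal (1,5-anhydro-2-deoxy-D-arabino-hex-1-enitol) | OC[C@H]1OC=C[C@@H](O)[C@@H]1O | starting material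
5 | (1R)-1-(furan-2-yl)ethane-1,2-diol | OC[C@@H](O)c1ccco1 | intermediate
6 | (1R)-2-{[tert-butyl(dimethyl)silyl]oxy}-1-(furan-2-yl)ethan-1-ol | CC(C)(C)[Si](C)(C)OC[C@@H](O)c1ccco1 | intermediate
7 | furyl boronate: (1R)-2-{[tert-butyl(dimethyl)silyl]oxy}-1-[5-(4,4,5,5-tetramethyl-1,3,2-dioxaborolan-2-yl)furan-2-yl]ethan-1-ol | CC(C)(C)[Si](C)(C)OC[C@@H](O)c1ccc(o1)B1OC(C)(C)C(C)(C)O1 | intermediate
8 | (1R)-2-{[tert-butyl(dimethyl)silyl]oxy}-1-{5-[(1Z)-3-{[tert-butyl(diphenyl)silyl]oxy}-1-(trimethylsilyl)prop-1-en-2-yl]furan-2-yl}ethan-1-ol | C[Si](C)(C)/C=C(\c1ccc(o1)[C@H](O)CO[Si](C)(C)C(C)(C)C)CO[Si](c1ccccc1)(c1ccccc1)C(C)(C)C | intermediate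
9 | (2R)-2-({[tert-butyl(dimethyl)silyl]oxy}methyl)-6-[(1Z)-3-{[tert-butyl(diphenyl)silyl]oxy}-1-(trimethylsilyl)prop-1-en-2-yl]-6-hydroxy-2H-pyran-3(6H)-one, both C6 epimers | C[Si](C)(C)/C=C(\C1(O)C=CC(=O)[C@@H](CO[Si](C)(C)C(C)(C)C)O1)CO[Si](c1ccccc1)(c1ccccc1)C(C)(C)C | intermediate
10 | (2R,6R)-2-({[tert-butyl(dimethyl)silyl]oxy}methyl)-6-[(1Z)-3-{[tert-butyl(diphenyl)silyl]oxy}-1-(trimethylsilyl)prop-1-en-2-yl]-2H-pyran-3(6H)-one | C[Si](C)(C)/C=C(\[C@H]1C=CC(=O)[C@@H](CO[Si](C)(C)C(C)(C)C)O1)CO[Si](c1ccccc1)(c1ccccc1)C(C)(C)C | intermediate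
11 | (2R,6R)-2-({[tert-butyl(dimethyl)silyl]oxy}methyl)-6-[(1Z)-3-{[tert-butyl(diphenyl)silyl]oxy}-1-(trimethylsilyl)prop-1-en-2-yl]oxan-3-one | C[Si](C)(C)/C=C(\[C@H]1CCC(=O)[C@@H](CO[Si](C)(C)C(C)(C)C)O1)CO[Si](c1ccccc1)(c1ccccc1)C(C)(C)C | intermediate
12 | (3R,4R,6R)-4-({[tert-butyl(dimethyl)silyl]oxy}methyl)-6-[(1Z)-3-{[tert-butyl(diphenyl)silyl]oxy}-1-(trimethylsilyl)prop-1-en-2-yl]-1,5-dioxaspiro[2.5]octane | C[Si](C)(C)/C=C(\[C@H]1CC[C@@]2(CO2)[C@@H](CO[Si](C)(C)C(C)(C)C)O1)CO[Si](c1ccccc1)(c1ccccc1)C(C)(C)C | intermediate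
13 | (3R,4R,6R)-4-({[tert-butyl(dimethyl)silyl]oxy}methyl)-6-[(1Z)-3-{[tert-butyl(diphenyl)silyl]oxy}-1-iodoprop-1-en-2-yl]-1,5-dioxaspiro[2.5]octane | I/C=C(\[C@H]1CC[C@@]2(CO2)[C@@H](CO[Si](C)(C)C(C)(C)C)O1)CO[Si](c1ccccc1)(c1ccccc1)C(C)(C)C | intermediate
14 | [(3R,4R,6R)-6-[(1Z)-3-{[tert-butyl(diphenyl)silyl]oxy}-1-iodoprop-1-en-2-yl]-1,5-dioxaspiro[2.5]octan-4-yl]methanol | I/C=C(\[C@H]1CC[C@@]2(CO2)[C@@H](CO)O1)CO[Si](c1ccccc1)(c1ccccc1)C(C)(C)C | intermediate
15 | (3R,4S,6R)-6-[(1Z)-3-{[tert-butyl(diphenyl)silyl]oxy}-1-iodoprop-1-en-2-yl]-1,5-dioxaspiro[2.5]octane-4-carbaldehyde | I/C=C(\[C@H]1CC[C@@]2(CO2)[C@@H](C=O)O1)CO[Si](c1ccccc1)(c1ccccc1)C(C)(C)C | intermediate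
16 | (5R)-5-{[(1R,2S,5R)-5-methyl-2-(propan-2-yl)cyclohexyl]oxy}furan-2(5H)-one | O=C1C=C[C@H](O[C@@H]2C[C@H](C)CC[C@H]2C(C)C)O1 | starting material
17 | dibromide: (5R)-3,4-dibromo-5-{[(1R,2S,5R)-5-methyl-2-(propan-2-yl)cyclohexyl]oxy}dihydrofuran-2(3H)-one | O=C1C(Br)C(Br)[C@H](O[C@@H]2C[C@H](C)CC[C@H]2C(C)C)O1 | intermediate
18 | (5R)-3-bromo-5-{[(1R,2S,5R)-5-methyl-2-(propan-2-yl)cyclohexyl]oxy}furan-2(5H)-one | BrC1=C[C@H](O[C@@H]2C[C@H](C)CC[C@H]2C(C)C)OC1=O | intermediate
19 | (5R)-3-(hydroxymethyl)-5-{[(1R,2S,5R)-5-methyl-2-(propan-2-yl)cyclohexyl]oxy}furan-2(5H)-one | OCC1=C[C@H](O[C@@H]2C[C@H](C)CC[C@H]2C(C)C)OC1=O | intermediate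
20 | (5R)-3-(bromomethyl)-5-{[(1R,2S,5R)-5-methyl-2-(propan-2-yl)cyclohexyl]oxy}furan-2(5H)-one | BrCC1=C[C@H](O[C@@H]2C[C@H](C)CC[C@H]2C(C)C)OC1=O | intermediate
21 | allylation adduct: 3-methylene-5-(menthyloxy)dihydrofuran-2(3H)-one whose C4 (C7 of the target) carries, trans to the menthyloxy group, the (6S) carbinol attached to C5 of the spiro-epoxy tetrahydropyran | I/C=C(\[C@H]1CC[C@@]2(CO2)[C@H](O1)[C@@H](O)[C@H]1[C@H](O[C@@H]2C[C@H](C)CC[C@H]2C(C)C)OC(=O)C1=C)CO[Si](c1ccccc1)(c1ccccc1)C(C)(C)C | intermediate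
22 | lactone aldehyde: trans-4-formyl-3-methylene-γ-butyrolactone (6S,7S) carrying at C6 the spiro-epoxy tetrahydropyran with the (Z)-iodoalkene arm | I/C=C(\[C@H]1CC[C@@]2(CO2)[C@H](O1)[C@H]1OC(=O)C(=C)[C@@H]1C=O)CO[Si](c1ccccc1)(c1ccccc1)C(C)(C)C | intermediate
23 | (1R,4R,5R,6S,7R,8R,9Z)-14-{[tert-butyl(diphenyl)silyl]oxy}-8-hydroxy-1,5:4,15-diepoxygermacra-9,11(13)-dien-6,12-olide | O[C@@H]1/C=C(/CO[Si](c2ccccc2)(c2ccccc2)C(C)(C)C)[C@H]2CC[C@@]3(CO3)[C@H](O2)[C@H]2OC(=O)C(=C)[C@@H]21 | intermediate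
24 | (1R,4R,5R,6S,7R,8R,9Z)-14-{[tert-butyl(diphenyl)silyl]oxy}-8-(methacryloyloxy)-1,5:4,15-diepoxygermacra-9,11(13)-dien-6,12-olide | C=C(C)C(=O)O[C@@H]1/C=C(/CO[Si](c2ccccc2)(c2ccccc2)C(C)(C)C)[C@H]2CC[C@@]3(CO3)[C@H](O2)[C@H]2OC(=O)C(=C)[C@@H]21 | intermediate
25 | (1R,4R,5R,6S,7R,8R,9Z)-14-hydroxy-8-(methacryloyloxy)-1,5:4,15-diepoxygermacra-9,11(13)-dien-6,12-olide | C=C(C)C(=O)O[C@@H]1/C=C(/CO)[C@H]2CC[C@@]3(CO3)[C@H](O2)[C@H]2OC(=O)C(=C)[C@@H]21 | intermediate
26 | (1R,4R,5R,6S,7R,8R,9E)-8-(methacryloyloxy)-14-oxo-1,5:4,15-diepoxygermacra-9,11(13)-dien-6,12-olide | C=C(C)C(=O)O[C@@H]1/C=C(/C=O)[C@H]2CC[C@@]3(CO3)[C@H](O2)[C@H]2OC(=O)C(=C)[C@@H]21 | target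

**Step count and risks**

Total step count: 19. Longest linear sequence: 14 steps (steps 3–12 and 16–19, from D-glucal 4).

Steps most likely to fail:

Step 16 (Proposed new method). Several processes can go wrong:
- The auxiliary-controlled allylation has to work against the Felkin–Anh preference of the α-alkoxy aldehyde, which may erode the C6/C7 selectivity.
- The chromium alkoxide may translactonise too slowly, so that no aldehyde is present when nickel is added.
- The β,γ-unsaturated aldehyde may isomerise into conjugation.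
- The ring closure may oligomerise or add to the wrong face of the C8 carbonyl.

The fallback sets out from 15 and 20 and divides the step into known operations. Indium powder in THF/H2O should mediate a Barbier allylation under Cram-chelate control through the ring oxygen, which here reinforces the auxiliary, and 21 would be isolated as the free alcohol. A neutral transesterification catalyst (ClBu2SnOSnBu2Cl, toluene, 60 °C) should then translactonise 21 to 22 with loss of menthol. A separate Nozaki–Hiyama–Kishi cyclisation of 22 (CrCl2, NiCl2 cat., DMF, high dilution) comes back to the route at 23. Should the ring closure deliver the C8-epimeric alcohol F1 instead, it would be esterified under Mitsunobu conditions (methacrylic acid, PPh3, DIAD), which inverts C8 and rejoins the route at 24.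

Step 9. The basic ylide may enolise the ketone towards C5, with β-elimination of the silyloxide, or the axial selectivity of the addition may be incomplete. The fallback sets out from 11 and separates C–C bond formation from ring closure. (Phenylthio)methyllithium (from thioanisole, n-BuLi, DABCO) should add at −78 °C, fast and irreversibly in the same axial sense, to give the β-hydroxy sulfide F2, from which a minor C4 epimer can be removed. S-Methylation with Me3O+ BF4− in CH2Cl2 should give the sulfonium salt F3, and aqueous NaOH should close it to the epoxide, which comes back to the route at 12.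

Step 5. The electron-rich 2-furyl boronate may undergo protodeboronation under aqueous base before it transmetalates to the hindered alkenylpalladium. The fallback sets out from 6. Double deprotonation (n-BuLi, 2.1 equiv, THF, −78 °C, kept cold to avoid silyl migration) and quenching with Bu3SnCl should give the isolable furylstannane F4. A Stille coupling with 3 under anhydrous conditions (Pd2(dba)3, tri(2-furyl)phosphine, CuI, DMF, 50 °C) comes back to the route at 8.

Further compounds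

F1 | step 16 | (1R,4R,5R,6S,7R,8S,9Z)-14-{[tert-butyl(diphenyl)silyl]oxy}-8-hydroxy-1,5:4,15-diepoxygermacra-9,11(13)-dien-6,12-olide (C8 epimer of 23) | O[C@H]1/C=C(/CO[Si](c2ccccc2)(c2ccccc2)C(C)(C)C)[C@H]2CC[C@@]3(CO3)[C@H](O2)[C@H]2OC(=O)C(=C)[C@@H]21
F2 | step 9 | (2R,3S,6R)-2-({[tert-butyl(dimethyl)silyl]oxy}methyl)-6-[(1Z)-3-{[tert-butyl(diphenyl)silyl]oxy}-1-(trimethylsilyl)prop-1-en-2-yl]-3-[(phenylsulfanyl)methyl]oxan-3-ol | C[Si](C)(C)/C=C(\[C@H]1CC[C@@](O)(CSc2ccccc2)[C@@H](CO[Si](C)(C)C(C)(C)C)O1)CO[Si](c1ccccc1)(c1ccccc1)C(C)(C)C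
F3 | step 9 | S-methyl sulfonium tetrafluoroborate of F2 | C[Si](C)(C)/C=C(\[C@H]1CC[C@@](O)(C[S+](C)c2ccccc2)[C@@H](CO[Si](C)(C)C(C)(C)C)O1)CO[Si](c1ccccc1)(c1ccccc1)C(C)(C)C.F[B-](F)(F)F
F4 | step 5 | (1R)-2-{[tert-butyl(dimethyl)silyl]oxy}-1-[5-(tributylstannyl)furan-2-yl]ethan-1-ol | CC(C)(C)[Si](C)(C)OC[C@@H](O)c1ccc(o1)[Sn](CCCC)(CCCC)CCCC
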